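**Plan**

- Cuts (cembrane numbering): the C7 acetate; the O–C11 and O–C8 bonds of the 1,2-dioxane (back to an allylic C11 chloride, a 7,8-epoxide and H2O2); C9–C10, redrawn as C9=C10 and cut by ring-closing metathesis; C10–C11 (vinyl addition); C12=C13 (Wittig); C1–C2 with the lactone C–O bond (2-carboalkoxyallylation); the C9 methylene and the epoxide on a geranyl acetate skeleton.
- Enabling feature: C9–C10 is the only carbon–carbon bond of the dioxane ring (C8, C9, C10, C11, O, O) flanked by both peroxide carbons, and it is also a bond of the 14-membered carbocycle. A vinyl group on epoxide carbon C8 and one on carbinol carbon C11 can be joined there, and diimide then erases the alkene.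
- Forward order: geranyl acetate gives the C2–C10 epoxy enal; chromium-catalysed union with a C13–C17 bromoenoate builds the γ-lactone; C11–C13 and the second vinyl group are added; metathesis closes the 14-membered ring; the 1,2-dioxane is made last (H2O2 opens the epoxide at C8, the hydroperoxide closes on C11); acetylation ends the route.
- Stereochemistry: C7 and C8 from Katsuki–Sharpless epoxidation (C8 inverted by H2O2); C1 and C2 from the catalyst-controlled, syn-selective allylation; C11 in the peroxide ring closure, where only the cis-bridged dioxane can span the macrocycle; E alkenes from geraniol and a stabilised ylide.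

Key step: step 13

Remark: positions are given in cembrane numbering (C1/C2 lactone ring-fusion carbons, C16 lactone carbonyl, C15=C17 exocyclic methylene, C7 acetoxy carbon, C8 and C11 peroxide carbons). The C11 carbinol is carried as a mixture of epimers from step 12 to step 18, because this centre is ionised and set anew in step 19. The alkene made in step 13 is drawn E (expected); a Z isomer would converge in step 15.

**Step 1**
Reactants: 1 geranyl acetate
Product: 2 (2E,6E)-8-hydroxy-3,7-dimethylocta-2,6-dien-1-yl acetate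
Conditions: SeO2 (cat.), tBuOOH (70% aq.), salicylic acid (cat.), CH2Cl2, rt
Reagents that add atoms: tert-butyl hydroperoxide, CC(C)(C)OO
Why: Selenium dioxide allylic oxidation (ene reaction, then [2,3]-sigmatropic shift, SeO2 recycled by tBuOOH) should attack the electron-rich terminal alkene at the methyl group trans to the chain and give the (E)-allylic alcohol, the C3=C4 alkene being deactivated by its allylic acetate.

**Step 2**
Reactants: 2 (2E,6E)-8-hydroxygeranyl acetate
Product: 3 (2E)-5-[(2S,3S)-3-(hydroxymethyl)-3-methyloxiran-2-yl]-3-methylpent-2-en-1-yl acetate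
Conditions: Ti(OiPr)4 (10 mol %), L-(+)-diethyl tartrate (12 mol %), tBuOOH (in decane), 4 Å molecular sieves, CH2Cl2, −20 °C
Reagents that add atoms: tert-butyl hydroperoxide, CC(C)(C)OO
Why: Katsuki–Sharpless asymmetric epoxidation touches only the alkene that carries the free allylic hydroxyl, and L-(+)-tartrate delivers oxygen to the face that gives the (2S,3S)-2,3-epoxy alcohol, as with other (E)-trisubstituted allylic alcohols, which sets C7 (S) and C8 (S).

**Step 3**
Reactants: 3 epoxy alcohol
Product: 4 (2E)-5-[(2S,3R)-3-formyl-3-methyloxiran-2-yl]-3-methylpent-2-en-1-yl acetate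
Conditions: Dess–Martin periodinane, pyridine, CH2Cl2, 0 °C → rt
Reagents that add atoms: none
Why: Dess–Martin oxidation of a 2,3-epoxy alcohol to the epoxy aldehyde is mild and buffered, and the α-carbon is fully substituted and cannot epimerise (the descriptor at C8 changes only because the priorities change).

**Step 4**
Reactants: 4 epoxy aldehyde
Product: 5 (2E)-5-[(2S,3S)-3-ethenyl-3-methyloxiran-2-yl]-3-methylpent-2-en-1-yl acetate
Conditions: Ph3PCH3Br, KN(SiMe3)2, THF, −78 → 0 °C
Reagents that add atoms: methyltriphenylphosphonium bromide, C[P+](c1ccccc1)(c1ccccc1)c1ccccc1.[Br-]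
Why: Wittig methylenation of the α,β-epoxy aldehyde with the salt-free ylide at low temperature should give the vinyl epoxide, the aldehyde reacting far faster than the acetate.

**Step 5**
Reactants: 5 vinyl epoxide acetate
Product: 6 (2E)-5-[(2S,3S)-3-ethenyl-3-methyloxiran-2-yl]-3-methylpent-2-en-1-ol
Conditions: K2CO3 (cat.), MeOH, 0 °C
Reagents that add atoms: none
Why: Base-catalysed transesterification (methanolysis) removes the primary acetate, and the vinyl epoxide is inert to these mildly basic conditions.

**Step 6**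
Reactants: 6 allylic alcohol
Product: 7 (2E)-5-[(2S,3S)-3-ethenyl-3-methyloxiran-2-yl]-3-methylpent-2-enal
Conditions: MnO2 (activated, excess), CH2Cl2, rt
Reagents that add atoms: none
Why: MnO2 oxidation is selective for allylic alcohols, neutral (safe for the epoxide) and does not isomerise the trisubstituted alkene.

**Step 7**
Reactants: 8 3-[(tert-butyldimethylsilyl)oxy]propanal; 9 methyl acrylate
Product: 10 methyl 5-[(tert-butyldimethylsilyl)oxy]-3-hydroxy-2-methylidenepentanoate (racemic)
Conditions: DABCO (0.5 equiv), MeOH, rt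
Reagents that add atoms: none
Why: In the Morita–Baylis–Hillman reaction the amine adds to the acrylate, the ammonium enolate adds to the aldehyde and elimination returns the amine; the new carbinol centre is racemic and is removed in step 8.

**Step 8**
Reactants: 10 Morita–Baylis–Hillman adduct
Product: 11 methyl (2Z)-2-(bromomethyl)-5-[(tert-butyldimethylsilyl)oxy]pent-2-enoate
Conditions: N-bromosuccinimide, Me2S, CH2Cl2, −20 → 0 °C
Reagents that add atoms: N-bromosuccinimide, O=C1CCC(=O)N1Br
Why: Corey–Kim-type bromination with allylic transposition (bromide attacks the alkoxysulfonium salt in the SN2′ sense) should give the more stable trisubstituted enoate with the C14 chain trans to the ester, which is the (Z)-bromide, and the neutral conditions spare the silyl ether.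

**Step 9**
Reactants: 7 epoxy enal; 11 (Z)-bromoenoate
Product: 13 (4S,5S)-4-{2-[(tert-butyldimethylsilyl)oxy]ethyl}-5-{(1E)-4-[(2S,3S)-3-ethenyl-3-methyloxiran-2-yl]-2-methylbut-1-en-1-yl}-3-methylideneoxolan-2-one, via hydroxy ester 12 (not isolated)
Conditions: CrCl2 (10 mol %), chiral 1,8-bis(oxazolinyl)carbazole ligand (12 mol %; the antipode that directs addition to the Re face, to be assigned on (E)-3-methylpent-2-enal), Mn powder, (C5H5)2ZrCl2, THF, 0 °C → rt; aqueous work-up
Reagents that add atoms: none
Why: Chromium-catalysed asymmetric 2-(alkoxycarbonyl)allylation (Nozaki–Hiyama type) with lactonisation: the (Z)-bromide gives an allylchromium species that adds through a closed chair transition state with the C14 chain cis to the metal-bearing CH2, so C1 and C2 form syn (cis-lactone), the ligand selects the Re face of the enal to give 1S,2S regardless of the remote epoxide, and the zirconium alkoxide closes onto the methyl ester while the non-silylating turnover reagent spares the vinyl epoxide.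

**Step 10**
Reactants: 13 silyl-protected lactone
Product: 14 (4S,5S)-5-{(1E)-4-[(2S,3S)-3-ethenyl-3-methyloxiran-2-yl]-2-methylbut-1-en-1-yl}-4-(2-hydroxyethyl)-3-methylideneoxolan-2-one
Conditions: Bu4NF, AcOH, THF, 0 °C → rt
Reagents that add atoms: none
Why: Fluoride cleaves the primary silyl ether, and the acetic acid buffer keeps the liberated alkoxide from adding to the methylene lactone or opening the epoxide.

**Step 11**
Reactants: 14 lactone alcohol; 15 2-(triphenylphosphoranylidene)propanal
Product: 17 (4S,5S)-5-{(1E)-4-[(2S,3S)-3-ethenyl-3-methyloxiran-2-yl]-2-methylbut-1-en-1-yl}-3-methylidene-4-[(2E)-3-methyl-4-oxobut-2-en-1-yl]oxolan-2-one, via lactone aldehyde 16 (not isolated)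
Conditions: Dess–Martin periodinane, CH2Cl2, 0 °C → rt; then 15, rt → 40 °C
Reagents that add atoms: none
Why: Dess–Martin oxidation followed in the same flask by Wittig olefination with the stabilised ylide should give the (E)-2-methyl enal (C11–C13) under thermodynamic control, and the less electrophilic enal product does not react a second time.

**Step 12**
Reactants: 17 dienal lactone; 18 vinylmagnesium bromide
Product: 19 (4S,5S)-5-{(1E)-4-[(2S,3S)-3-ethenyl-3-methyloxiran-2-yl]-2-methylbut-1-en-1-yl}-4-[(2E)-4-hydroxy-3-methylhexa-2,5-dien-1-yl]-3-methylideneoxolan-2-one (both C11 epimers)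
Conditions: 18 (1.1 equiv), THF, −78 °C; then H2O
Reagents that add atoms: none
Why: Grignard 1,2-addition to the enal at −78 °C is far faster than attack on the lactone carbonyl, the acrylate or the epoxide; no facial control is sought at C11 because this centre is ionised in step 19.

**Step 13**
Reactants: 19 seco diene
Product: 20 (1S,2S,3E,7S,8S,9E,12E)-7,8-epoxy-11-hydroxycembra-3,9,12,15(17)-tetraen-16,2-olide (both C11 epimers)
Conditions: second-generation Grubbs catalyst RuCl2(H2IMes)(PCy3)(=CHPh) (10 mol %, in portions), 1,4-benzoquinone (10 mol %), CH2Cl2 (0.001 M), 40 °C, argon purge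
Reagents that add atoms: none
Why: Ruthenium-carbene olefin metathesis: the benzylidene initiates at the unhindered vinyl group of the C11 allylic alcohol, the C10 alkylidene undergoes intramolecular [2+2] cycloaddition with the vinyl group on C8, and retro-[2+2] of the ruthenacyclobutane forms C9=C10 and a ruthenium methylidene that leaves as ethylene. The closest known reaction type is macrocyclic ring-closing metathesis of α,ω-dienes to 12- to 16-membered rings with this catalyst, in which epoxides, free allylic alcohols and acrylates are tolerated. The 14-membered ring is closed end to end between the two terminal alkenes, the two former vinyl CH carbons becoming ring members C9 and C10 of an endocyclic disubstituted alkene. No stereocentre is formed, and the geometry of C9=C10 (E expected) does not matter because step 15 saturates this bond. The step needs site selectivity for the two monosubstituted alkenes over the trisubstituted C3=C4 and C12=C13 alkenes and the 1,1-disubstituted acrylate: the vinyl group on the fully substituted C8 is too hindered to take up the carbene, so the six-ring closure from C9 onto C3=C4 has no entry, the E geometry of C12=C13 forbids small-ring closure from C10 onto the acrylate, and high dilution with removal of ethylene disfavours oligomers. Benzoquinone is added to suppress ruthenium-hydride isomerisation of the allylic alcohol to a ketone.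

**Step 14**
Reactants: 20 macrocyclic dienol
Product: 21 17-(dimethylamino)-15,17-dihydro derivative of 20 (C15 and C11 epimers)
Conditions: Me2NH (2 M in THF), MeOH, 0 °C → rt
Reagents that add atoms: dimethylamine, CNC
Why: Aza-Michael addition of a secondary amine is the standard reversible protection of an α-methylene lactone and removes the conjugated 1,1-disubstituted alkene that diimide would otherwise reduce; the new C15 centre forms unselectively and is destroyed again in step 16.

**Step 15**
Reactants: 21 amine adduct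
Product: 22 (1S,2R,3E,7S,8S,12E)-17-(dimethylamino)-7,8-epoxy-11-hydroxycembra-3,12-dien-16,2-olide (C15 and C11 epimers)
Conditions: 2-nitrobenzenesulfonylhydrazide (excess, in portions), Et3N, CH2Cl2, rt
Reagents that add atoms: none
Why: Diimide reduction delivers H2 suprafacially to the least substituted alkene, so C9=C10 of either geometry should be saturated while the trisubstituted C3=C4 and C12=C13 alkenes react much more slowly and the epoxide is not hydrogenolysed.

**Step 16**
Reactants: 22 saturated amine adduct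
Product: 24 (1S,2S,3E,7S,8S,12E)-7,8-epoxy-11-hydroxycembra-3,12,15(17)-trien-16,2-olide (both C11 epimers), via trimethylammonium iodide 23 (not isolated)
Conditions: MeI, MeOH, rt; then NaHCO3 (aq), CH2Cl2, rt
Reagents that add atoms: none
Why: Quaternisation and base-induced elimination of trimethylamine (Hofmann-type retro-Michael, E1cB through the lactone enolate) regenerates the α-methylene lactone; H15 is the only β-hydrogen, so only the exocyclic alkene can form, and the basic medium keeps the C11 hydroxyl from opening the epoxide.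

**Step 17**
Reactants: 24 epoxy allylic alcohol
Product: 25 (1S,2S,3E,7S,8S,12E)-11-chloro-7,8-epoxycembra-3,12,15(17)-trien-16,2-olide (both C11 epimers)
Conditions: PPh3, hexachloroacetone, CH2Cl2, −20 → 0 °C
Reagents that add atoms: hexachloroacetone, O=C(C(Cl)(Cl)Cl)C(Cl)(Cl)Cl
Why: Appel-type deoxychlorination under neutral conditions replaces the C11 hydroxyl, which under the acid of step 18 would open the epoxide at C8 by 5-exo attack to a tetrahydrofuran, by a leaving group; the C11 configuration and any allylic transposition do not matter because step 19 ionises this position.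

**Step 18**
Reactants: 25 chloro epoxide
Product: 26 (1S,2S,3E,7S,8R,12E)-11-chloro-8-hydroperoxy-7-hydroxycembra-3,12,15(17)-trien-16,2-olide (both C11 epimers)
Conditions: H2O2 (anhydrous, in Et2O), H3PMo12O40 (3 mol %), Et2O, 0 °C
Reagents that add atoms: hydrogen peroxide, OO
Why: Acid-catalysed perhydrolysis of a trisubstituted epoxide: H2O2 attacks the more substituted C8 from the face opposite the epoxide oxygen, so C8 is inverted (S to R) while C7 keeps its configuration as the free secondary hydroxyl, and no hydroxyl is in place for transannular attack.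

**Step 19**
Reactants: 26 hydroperoxy chloride
Product: 27 (1S,2S,3E,7S,8R,11S,12E)-8,11-epidioxy-7-hydroxycembra-3,12,15(17)-trien-16,2-olide
Conditions: Ag2O (3 equiv), AgOSO2CF3 (cat.), 4 Å molecular sieves, CH2Cl2, −20 °C → rt, dark
Reagents that add atoms: none
Why: Silver-assisted intramolecular O-alkylation of a hydroperoxide by a halide (6-exo closure to a cyclic peroxide): silver ionises either C11 epimer, or a transposed C13 chloride, to the same allyl cation, the C8 hydroperoxide (as its silver salt, more nucleophilic than the C7 hydroxyl) closes the six-membered ring at C11 in preference to the eight-membered ring at C13, and C11 should emerge S because only the cis-bridged dioxane, with C7 and C12 on the same face of the six-membered ring, can span the 14-membered ring without strain.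

**Step 20**
Reactants: 27 peroxy alcohol
Product: 28 (1S,2S,3E,7S,8R,11S,12E)-7-acetoxy-8,11-epidioxycembra-3,12,15(17)-trien-16,2-olide (CNP0238885.7)
Conditions: Ac2O, pyridine, 4-(dimethylamino)pyridine (cat.), CH2Cl2, 0 °C → rt
Reagents that add atoms: acetic anhydride, CC(=O)OC(C)=O
Why: Nucleophile-catalysed acylation of the secondary C7 alcohol; the dialkyl peroxide, the trisubstituted alkenes and the α-methylene lactone tolerate these mild conditions and no stereocentre is touched.

**Compound list**

1 | geranyl acetate, (2E)-3,7-dimethylocta-2,6-dien-1-yl acetate | CC(C)=CCC/C(C)=C/COC(C)=O | starting material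
2 | (2E,6E)-8-hydroxy-3,7-dimethylocta-2,6-dien-1-yl acetate | OC/C(C)=C/CC/C(C)=C/COC(C)=O | intermediate
3 | (2E)-5-[(2S,3S)-3-(hydroxymethyl)-3-methyloxiran-2-yl]-3-methylpent-2-en-1-yl acetate | OC[C@]1(C)O[C@H]1CC/C(C)=C/COC(C)=O | intermediate
4 | (2E)-5-[(2S,3R)-3-formyl-3-methyloxiran-2-yl]-3-methylpent-2-en-1-yl acetate | O=C[C@]1(C)O[C@H]1CC/C(C)=C/COC(C)=O | intermediate
5 | (2E)-5-[(2S,3S)-3-ethenyl-3-methyloxiran-2-yl]-3-methylpent-2-en-1-yl acetate | C=C[C@]1(C)O[C@H]1CC/C(C)=C/COC(C)=O | intermediate
6 | (2E)-5-[(2S,3S)-3-ethenyl-3-methyloxiran-2-yl]-3-methylpent-2-en-1-ol | C=C[C@]1(C)O[C@H]1CC/C(C)=C/CO | intermediate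
7 | (2E)-5-[(2S,3S)-3-ethenyl-3-methyloxiran-2-yl]-3-methylpent-2-enal | C=C[C@]1(C)O[C@H]1CC/C(C)=C/C=O | intermediate
8 | 3-[(tert-butyldimethylsilyl)oxy]propanal | O=CCCO[Si](C)(C)C(C)(C)C | starting material
9 | methyl acrylate | C=CC(=O)OC | starting material
10 | methyl 5-[(tert-butyldimethylsilyl)oxy]-3-hydroxy-2-methylidenepentanoate (racemic) | C=C(C(=O)OC)C(O)CCO[Si](C)(C)C(C)(C)C | intermediate
11 | methyl (2Z)-2-(bromomethyl)-5-[(tert-butyldimethylsilyl)oxy]pent-2-enoate | COC(=O)/C(CBr)=C/CCO[Si](C)(C)C(C)(C)C | intermediate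
12 | methyl (3S,4S,5E)-3-{2-[(tert-butyldimethylsilyl)oxy]ethyl}-8-[(2S,3S)-3-ethenyl-3-methyloxiran-2-yl]-4-hydroxy-6-methyl-2-methylideneoct-5-enoate (formed as its zirconium alkoxide) | COC(=O)C(=C)[C@H](CCO[Si](C)(C)C(C)(C)C)[C@@H](O)/C=C(C)/CC[C@@H]1O[C@@]1(C)C=C | intermediate (not isolated)
13 | (4S,5S)-4-{2-[(tert-butyldimethylsilyl)oxy]ethyl}-5-{(1E)-4-[(2S,3S)-3-ethenyl-3-methyloxiran-2-yl]-2-methylbut-1-en-1-yl}-3-methylideneoxolan-2-one | C=C[C@]1(C)O[C@H]1CC/C(C)=C/[C@@H]1OC(=O)C(=C)[C@@H]1CCO[Si](C)(C)C(C)(C)C | intermediate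
14 | (4S,5S)-5-{(1E)-4-[(2S,3S)-3-ethenyl-3-methyloxiran-2-yl]-2-methylbut-1-en-1-yl}-4-(2-hydroxyethyl)-3-methylideneoxolan-2-one | C=C[C@]1(C)O[C@H]1CC/C(C)=C/[C@@H]1OC(=O)C(=C)[C@@H]1CCO | intermediate
15 | 2-(triphenylphosphoranylidene)propanal | CC(C=O)=P(c1ccccc1)(c1ccccc1)c1ccccc1 | starting material
16 | (4S,5S)-5-{(1E)-4-[(2S,3S)-3-ethenyl-3-methyloxiran-2-yl]-2-methylbut-1-en-1-yl}-3-methylidene-4-(2-oxoethyl)oxolan-2-one | C=C[C@]1(C)O[C@H]1CC/C(C)=C/[C@@H]1OC(=O)C(=C)[C@@H]1CC=O | intermediate (not isolated)
17 | (4S,5S)-5-{(1E)-4-[(2S,3S)-3-ethenyl-3-methyloxiran-2-yl]-2-methylbut-1-en-1-yl}-3-methylidene-4-[(2E)-3-methyl-4-oxobut-2-en-1-yl]oxolan-2-one | C=C[C@]1(C)O[C@H]1CC/C(C)=C/[C@@H]1OC(=O)C(=C)[C@@H]1C/C=C(C)/C=O | intermediate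
18 | vinylmagnesium bromide | C=C[Mg]Br | starting material
19 | (4S,5S)-5-{(1E)-4-[(2S,3S)-3-ethenyl-3-methyloxiran-2-yl]-2-methylbut-1-en-1-yl}-4-[(2E)-4-hydroxy-3-methylhexa-2,5-dien-1-yl]-3-methylideneoxolan-2-one (both epimers at the carbinol carbon, C11) | C=C[C@]1(C)O[C@H]1CC/C(C)=C/[C@@H]1OC(=O)C(=C)[C@@H]1C/C=C(C)/C(O)C=C | intermediate
20 | (1S,2S,3E,7S,8S,9E,12E)-7,8-epoxy-11-hydroxycembra-3,9,12,15(17)-tetraen-16,2-olide (both C11 epimers) | C[C@@]12O[C@H]1CC/C(C)=C/[C@@H]1OC(=O)C(=C)[C@@H]1C/C=C(C)/C(O)/C=C/2 | intermediate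
21 | (1S,2R,3E,7S,8S,9E,12E)-17-(dimethylamino)-7,8-epoxy-11-hydroxycembra-3,9,12-trien-16,2-olide (C15 and C11 epimers) | C[C@@]12O[C@H]1CC/C(C)=C/[C@@H]1OC(=O)C(CN(C)C)[C@@H]1C/C=C(C)/C(O)/C=C/2 | intermediate
22 | (1S,2R,3E,7S,8S,12E)-17-(dimethylamino)-7,8-epoxy-11-hydroxycembra-3,12-dien-16,2-olide (C15 and C11 epimers) | C[C@@]12O[C@H]1CC/C(C)=C/[C@@H]1OC(=O)C(CN(C)C)[C@@H]1C/C=C(C)/C(O)CC2 | intermediate
23 | 17-(trimethylammonio) analogue of 22, iodide salt | C[C@@]12O[C@H]1CC/C(C)=C/[C@@H]1OC(=O)C(C[N+](C)(C)C)[C@@H]1C/C=C(C)/C(O)CC2.[I-] | intermediate (not isolated)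
24 | (1S,2S,3E,7S,8S,12E)-7,8-epoxy-11-hydroxycembra-3,12,15(17)-trien-16,2-olide (both C11 epimers) | C[C@@]12O[C@H]1CC/C(C)=C/[C@@H]1OC(=O)C(=C)[C@@H]1C/C=C(C)/C(O)CC2 | intermediate
25 | (1S,2S,3E,7S,8S,12E)-11-chloro-7,8-epoxycembra-3,12,15(17)-trien-16,2-olide (both C11 epimers) | C[C@@]12O[C@H]1CC/C(C)=C/[C@@H]1OC(=O)C(=C)[C@@H]1C/C=C(C)/C(Cl)CC2 | intermediate
26 | (1S,2S,3E,7S,8R,12E)-11-chloro-8-hydroperoxy-7-hydroxycembra-3,12,15(17)-trien-16,2-olide (both C11 epimers) | C=C1C(=O)O[C@H]2/C=C(\C)CC[C@H](O)[C@@](OO)(C)CCC(Cl)/C(C)=C/C[C@@H]12 | intermediate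
27 | (1S,2S,3E,7S,8R,11S,12E)-8,11-epidioxy-7-hydroxycembra-3,12,15(17)-trien-16,2-olide | C=C1C(=O)O[C@H]2/C=C(\C)CC[C@H](O)[C@@]3(C)CC[C@H](OO3)/C(C)=C/C[C@@H]12 | intermediate
28 | (1S,2S,3E,7S,8R,11S,12E)-7-acetoxy-8,11-epidioxycembra-3,12,15(17)-trien-16,2-olide, CNP0238885.7 | C=C1C(=O)O[C@H]2/C=C(\C)CC[C@H](OC(C)=O)[C@@]3(C)CC[C@H](OO3)/C(C)=C/C[C@@H]12 | target

**Step count and risks**

Total step count: 20. Longest linear sequence: 18 steps (steps 1–6 and 9–20, from geranyl acetate); steps 7 and 8 make the side fragment.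

Steps most likely to fail:

1. Step 19 (silver-assisted peroxide closure). The allyl cation at C11 may be captured by the C7 hydroxyl (a tetrahydropyran), lose a proton to a diene, or close to the trans-bridged C11 epimer. The fallback forms the two C–O bonds in the opposite order, so that no free C7 hydroxyl exists when C11 is ionised. It sets out from chloride 25: silver trifluoroacetate AgOCOCF3 with anhydrous ethereal H2O2 at −20 °C (silver-assisted perhydrolysis of an allylic halide) should give (1S,2S,3E,7S,8S,11S,12E)-7,8-epoxy-11-hydroperoxycembra-3,12,15(17)-trien-16,2-olide F1 together with its C11 epimer. Acid-catalysed 6-exo opening of the epoxide at C8 by the hydroperoxide (Amberlyst-15 or camphorsulfonic acid, CH2Cl2), a known hydroperoxide–epoxide cyclisation that inverts C8, should then convert the 11S epimer into 27, where the route is rejoined. The 11R epimer cannot reach the rear face of C8 and is separated.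

2. Step 13 (ring-closing metathesis). Intermolecular metathesis of the C11 vinyl groups (oligomers), or carbene transfer to the C8 vinyl group followed by six-ring closure onto C3=C4 with loss of the lactone half, may outrun macrocyclisation. The ring would then be closed at C10–C11 by an intramolecular Nozaki–Hiyama–Kishi reaction, which gives the same product.
   - The fallback leaves the route at epoxy aldehyde 4: Takai olefination (CHI3, CrCl2, THF, 0 °C) should give (2E)-5-{(2S,3S)-3-[(E)-2-iodoethenyl]-3-methyloxiran-2-yl}-3-methylpent-2-en-1-yl acetate F2.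
   - Methanolysis and MnO2 oxidation as in steps 5 and 6 lead through the iodoalkenyl alcohol F3 to the iodoalkenyl enal F4.
   - Coupling with 11 as in step 9 (alkenyl iodides do not react with CrCl2 unless NiCl2 is added) gives, by way of the iodoalkenyl hydroxy ester F5, the iodoalkenyl silyl lactone F6.
   - Desilylation as in step 10 gives the iodoalkenyl lactone alcohol F7, and oxidation–Wittig homologation as in step 11 gives, through the iodoalkenyl lactone aldehyde F8, the iodoalkenyl dienal F9.
   - CrCl2 with NiCl2 (cat.) in DMSO–THF at high dilution should add the C10 alkenylchromium species to the C11 aldehyde and rejoin the route at 20 (9E, both C11 epimers).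

3. Step 9 (asymmetric allylation). Facial selectivity of the chromium catalyst with a γ-substituted allyl bromide may be insufficient, or the vinyl epoxide may be lost in the Lewis-acidic reducing medium. The fallback separates bond formation from enantioselection. It sets out from 7 and 11: indium-mediated Barbier coupling (In powder, THF–H2O, rt), which is syn-selective for (Z)-2-(bromomethyl)alk-2-enoates and leaves epoxides alone, should give 12 together with its (1R,2R) diastereomer, the methyl (3R,4R,5E)-hydroxy ester F10. Kinetic resolution by Katsuki–Sharpless epoxidation (Ti(OiPr)4, L-(+)-diisopropyl tartrate, tBuOOH, −20 °C) should epoxidise the C3=C4 alkene of F10 to the anti epoxy alcohol F11 and leave 12 untouched. Warming recovered 12 with 2-hydroxypyridine (cat.) in toluene closes the lactone and rejoins the route at 13.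

**Further compounds**

F1 | step 19 | (1S,2S,3E,7S,8S,11S,12E)-7,8-epoxy-11-hydroperoxycembra-3,12,15(17)-trien-16,2-olide | C[C@@]12O[C@H]1CC/C(C)=C/[C@@H]1OC(=O)C(=C)[C@@H]1C/C=C(C)/[C@@H](OO)CC2
F2 | step 13 | (2E)-5-{(2S,3S)-3-[(E)-2-iodoethenyl]-3-methyloxiran-2-yl}-3-methylpent-2-en-1-yl acetate | I/C=C/[C@]1(C)O[C@H]1CC/C(C)=C/COC(C)=O
F3 | step 13 | (2E)-5-{(2S,3S)-3-[(E)-2-iodoethenyl]-3-methyloxiran-2-yl}-3-methylpent-2-en-1-ol | I/C=C/[C@]1(C)O[C@H]1CC/C(C)=C/CO
F4 | step 13 | (2E)-5-{(2S,3S)-3-[(E)-2-iodoethenyl]-3-methyloxiran-2-yl}-3-methylpent-2-enal | I/C=C/[C@]1(C)O[C@H]1CC/C(C)=C/C=O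
F5 | step 13 | methyl (3S,4S,5E)-3-{2-[(tert-butyldimethylsilyl)oxy]ethyl}-4-hydroxy-8-{(2S,3S)-3-[(E)-2-iodoethenyl]-3-methyloxiran-2-yl}-6-methyl-2-methylideneoct-5-enoate | COC(=O)C(=C)[C@H](CCO[Si](C)(C)C(C)(C)C)[C@@H](O)/C=C(C)/CC[C@@H]1O[C@@]1(C)/C=C/I
F6 | step 13 | (4S,5S)-4-{2-[(tert-butyldimethylsilyl)oxy]ethyl}-5-[(1E)-4-{(2S,3S)-3-[(E)-2-iodoethenyl]-3-methyloxiran-2-yl}-2-methylbut-1-en-1-yl]-3-methylideneoxolan-2-one | I/C=C/[C@]1(C)O[C@H]1CC/C(C)=C/[C@@H]1OC(=O)C(=C)[C@@H]1CCO[Si](C)(C)C(C)(C)C
F7 | step 13 | (4S,5S)-4-(2-hydroxyethyl)-5-[(1E)-4-{(2S,3S)-3-[(E)-2-iodoethenyl]-3-methyloxiran-2-yl}-2-methylbut-1-en-1-yl]-3-methylideneoxolan-2-one | I/C=C/[C@]1(C)O[C@H]1CC/C(C)=C/[C@@H]1OC(=O)C(=C)[C@@H]1CCO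
F8 | step 13 | (4S,5S)-5-[(1E)-4-{(2S,3S)-3-[(E)-2-iodoethenyl]-3-methyloxiran-2-yl}-2-methylbut-1-en-1-yl]-3-methylidene-4-(2-oxoethyl)oxolan-2-one | I/C=C/[C@]1(C)O[C@H]1CC/C(C)=C/[C@@H]1OC(=O)C(=C)[C@@H]1CC=O
F9 | step 13 | (4S,5S)-5-[(1E)-4-{(2S,3S)-3-[(E)-2-iodoethenyl]-3-methyloxiran-2-yl}-2-methylbut-1-en-1-yl]-3-methylidene-4-[(2E)-3-methyl-4-oxobut-2-en-1-yl]oxolan-2-one | I/C=C/[C@]1(C)O[C@H]1CC/C(C)=C/[C@@H]1OC(=O)C(=C)[C@@H]1C/C=C(C)/C=O
F10 | step 9 | methyl (3R,4R,5E)-3-{2-[(tert-butyldimethylsilyl)oxy]ethyl}-8-[(2S,3S)-3-ethenyl-3-methyloxiran-2-yl]-4-hydroxy-6-methyl-2-methylideneoct-5-enoate (the 1R,2R diastereomer of 12) | COC(=O)C(=C)[C@@H](CCO[Si](C)(C)C(C)(C)C)[C@H](O)/C=C(C)/CC[C@@H]1O[C@@]1(C)C=C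
F11 | step 9 | 5,6-epoxide of F10 with both new epoxide carbons S (cembrane C3 and C4), the anti epoxy alcohol | COC(=O)C(=C)[C@@H](CCO[Si](C)(C)C(C)(C)C)[C@H](O)[C@@H]2O[C@@]2(C)CC[C@@H]1O[C@@]1(C)C=C
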